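**Plan**
- Retrosynthesis first cuts the C3–OMe bond and the C3–O bond, leaving 5,7,8-trimethoxy-2-(2-methoxyphenyl)chromen-4-one; ring C is then opened at three bonds at once, C4a–C4, C4–C3 and O1–C2.
- This works because C4 is a single carbonyl carbon between C4a of ring A and C3, and O1 sits on C8a next to C4a: ring C equals an ortho-iodophenol (C8a–OH, C4a–I), CO (C4) and a terminal arylalkyne (C3, C2 and ring B).
- The iodophenol goes back to 2-hydroxy-4,6-dimethoxybenzaldehyde: the formyl carbon is exchanged for oxygen (Baeyer–Villiger) and iodine enters by acetal-directed lithiation.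
- Forward: ring A is prepared in five steps, ring C closes as rings A and B are joined in one carbonylative annulation, and the C3 oxygen is added last by lithiation–borylation–oxidation and methylation.
- Stereochemistry: the target has no stereocentre, so none has to be set.

Key step: step 6

Remark: β-amino enone 12 is written without a fixed C=C geometry, since such push–pull alkenes interconvert and either form can close; epoxide F6 of the third fallback would be racemic, its cis ring fusion being forced by the three-membered ring.

**Step 1**
Reactants: 1 2-hydroxy-4,6-dimethoxybenzaldehyde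
Product: 2 2-(methoxymethoxy)-4,6-dimethoxybenzaldehyde
Conditions: NaH, DMF, 0 °C; MOMCl, 0 °C → rt
Reagents that add atoms: chloromethyl methyl ether, COCCl
Why: Williamson-type O-alkylation, in which the sodium phenoxide displaces chloride from the reactive α-chloro ether; the acetal should survive the peracid, base and organolithium steps that follow and later serves as the directing group.

**Step 2**
Reactants: 2 2-(methoxymethoxy)-4,6-dimethoxybenzaldehyde
Product: 4 2,4-dimethoxy-6-(methoxymethoxy)phenol, via aryl formate 3 (not isolated)
Conditions: mCPBA, CH2Cl2, 0 °C → rt; then K2CO3 (cat.), MeOH, 0 °C, argon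
Reagents that add atoms: 3-chloroperbenzoic acid, OOC(=O)c1cccc(Cl)c1
Why: Baeyer–Villiger (Dakin-type) oxidation, in which the aryl group, enriched by two ortho and one para oxygen substituents, migrates in preference to hydride, and the formate is then cleaved by mild transesterification that leaves the acetal and the methyl ethers intact.

**Step 3**
Reactants: 4 2,4-dimethoxy-6-(methoxymethoxy)phenol
Product: 5 1,2,5-trimethoxy-3-(methoxymethoxy)benzene
Conditions: MeI, K2CO3, acetone, reflux
Reagents that add atoms: iodomethane, CI
Why: Williamson ether synthesis on a phenoxide, carried out at once because the electron-rich phenol 4 is sensitive to air.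

**Step 4**
Reactants: 5 1,2,5-trimethoxy-3-(methoxymethoxy)benzene
Product: 7 2-iodo-1,4,5-trimethoxy-3-(methoxymethoxy)benzene, via aryllithium 6 (not isolated)
Conditions: n-BuLi, TMEDA, THF, 0 °C; then I2, THF, −78 °C → rt
Reagents that add atoms: n-butyllithium, [Li]CCCC (lithium, into 6 only); iodine, II
Why: Directed ortho-metalation, in which the acetal is a stronger directing group than a methyl ether and its only free ortho position lies between it and a methoxy group, so butyllithium should remove that doubly flanked proton in preference to the one between two methoxy groups, and iodine then traps the aryllithium at carbon.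

**Step 5**
Reactants: 7 2-iodo-1,4,5-trimethoxy-3-(methoxymethoxy)benzene
Product: 8 2-iodo-3,5,6-trimethoxyphenol
Conditions: HCl (cat.), MeOH, 40 °C
Reagents that add atoms: none
Why: Acid-catalysed acetal exchange with methanol removes the methoxymethyl group under conditions too mild to cleave aryl methyl ethers or the C–I bond.

**Step 6**
Reactants: 8 2-iodo-3,5,6-trimethoxyphenol; 9 carbon monoxide; 10 2-ethynylanisole (1-ethynyl-2-methoxybenzene)
Product: 13 5,7,8-trimethoxy-2-(2-methoxyphenyl)-4H-chromen-4-one, via hydroxyaryl ynone 11 (not isolated), via β-amino enone 12 (not isolated)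
Conditions: PdCl2(PPh3)2 (5 mol %), CO (20 bar), Et2NH, 120 °C
Reagents that add atoms: diethylamine, CCNCC (into 12 only; expelled again on ring closure)
Why: Zerovalent palladium formed from PdCl2(PPh3)2 inserts into the C–I bond of 8, migratory insertion of CO gives an aroylpalladium iodide, and copper-free alkynylation with 10 followed by reductive elimination delivers hydroxyaryl ynone 11, which creates the C4a–C4 and C4–C3 bonds. Diethylamine then adds to the ynone to give β-amino enone 12, and the phenol oxygen displaces the amine at C2 by addition–elimination, which creates the O1–C2 bond. The closest known reaction type is the palladium-catalysed carbonylative Sonogashira annulation of 2-iodophenols, CO and terminal arylalkynes to flavones. Ring C closes in the 6-endo mode (6-endo-trig on 12, formally 6-endo-dig on 11), and no stereocentre is created. The step needs carbonylative over direct coupling, which CO pressure and the absence of copper should secure, and 6-endo over 5-exo closure (flavone, not aurone), which the secondary amine should secure by making C2 the electrophilic carbon. The ortho relationship of iodine and hydroxyl in 8 fixes C4a and O1 on neighbouring carbons, so the 5,7,8-pattern of ring A cannot scramble.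

**Step 7**
Reactants: 13 5,7,8-trimethoxy-2-(2-methoxyphenyl)-4H-chromen-4-one
Product: 16 3-hydroxy-5,7,8-trimethoxy-2-(2-methoxyphenyl)-4H-chromen-4-one, via 3-lithioflavone 14 (not isolated), via flavon-3-yl boronate 15 (not isolated)
Conditions: LiN(iPr)2, THF, −78 °C; B(OMe)3, −78 → 0 °C; AcOH, 30% aq. H2O2, 0 °C → rt
Reagents that add atoms: lithium diisopropylamide, [Li]N(C(C)C)C(C)C (lithium, into 14 only); trimethyl borate, COB(OC)OC (boron and two methoxy groups, into 15 only); hydrogen peroxide, OO
Why: Deprotonation of the flavone at C3 by the lithium amide gives a vinyllithium held by the C4 carbonyl oxygen, which is trapped by the borate and then undergoes the peroxide-induced 1,2-shift of carbon from boron to oxygen (boronate oxidation), a known route from 5-alkoxyflavones to flavonols.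

**Step 8**
Reactants: 16 3-hydroxy-5,7,8-trimethoxy-2-(2-methoxyphenyl)-4H-chromen-4-one
Product: 17 3,5,7,8-tetramethoxy-2-(2-methoxyphenyl)-4H-chromen-4-one
Conditions: MeI, K2CO3, acetone, reflux
Reagents that add atoms: iodomethane, CI
Why: Williamson methylation of the acidic 3-hydroxyl of the flavonol, the only free hydroxyl in 16.

**Compound list**
1 | 2-hydroxy-4,6-dimethoxybenzaldehyde | COc1cc(O)c(C=O)c(OC)c1 | starting material
2 | 2-(methoxymethoxy)-4,6-dimethoxybenzaldehyde | COCOc1cc(OC)cc(OC)c1C=O | intermediate
3 | 2,4-dimethoxy-6-(methoxymethoxy)phenyl formate | COCOc1cc(OC)cc(OC)c1OC=O | intermediate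
4 | 2,4-dimethoxy-6-(methoxymethoxy)phenol | COCOc1cc(OC)cc(OC)c1O | intermediate
5 | 1,2,5-trimethoxy-3-(methoxymethoxy)benzene | COCOc1cc(OC)cc(OC)c1OC | intermediate
6 | [3,4,6-trimethoxy-2-(methoxymethoxy)phenyl]lithium | COCOc1c([Li])c(OC)cc(OC)c1OC | intermediate
7 | 2-iodo-1,4,5-trimethoxy-3-(methoxymethoxy)benzene | COCOc1c(I)c(OC)cc(OC)c1OC | intermediate
8 | 2-iodo-3,5,6-trimethoxyphenol | Oc1c(I)c(OC)cc(OC)c1OC | intermediate
9 | carbon monoxide | [C-]#[O+] | starting material
10 | 2-ethynylanisole (1-ethynyl-2-methoxybenzene) | COc1ccccc1C#C | starting material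
11 | 1-(2-hydroxy-3,4,6-trimethoxyphenyl)-3-(2-methoxyphenyl)prop-2-yn-1-one | COc1ccccc1C#CC(=O)c1c(O)c(OC)c(OC)cc1OC | intermediate
12 | 3-(diethylamino)-1-(2-hydroxy-3,4,6-trimethoxyphenyl)-3-(2-methoxyphenyl)prop-2-en-1-one | CCN(CC)C(=CC(=O)c1c(O)c(OC)c(OC)cc1OC)c1ccccc1OC | intermediate
13 | 5,7,8-trimethoxy-2-(2-methoxyphenyl)-4H-chromen-4-one | COc1ccccc1-c1cc(=O)c2c(OC)cc(OC)c(OC)c2o1 | intermediate
14 | 3-lithio-5,7,8-trimethoxy-2-(2-methoxyphenyl)-4H-chromen-4-one | COc1ccccc1-c1oc2c(OC)c(OC)cc(OC)c2c(=O)c1[Li] | intermediate
15 | dimethyl [5,7,8-trimethoxy-2-(2-methoxyphenyl)-4-oxo-4H-chromen-3-yl]boronate | COc1ccccc1-c1oc2c(OC)c(OC)cc(OC)c2c(=O)c1B(OC)OC | intermediate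
16 | 3-hydroxy-5,7,8-trimethoxy-2-(2-methoxyphenyl)-4H-chromen-4-one | COc1ccccc1-c1oc2c(OC)c(OC)cc(OC)c2c(=O)c1O | intermediate
17 | 3,5,7,8-tetramethoxy-2-(2-methoxyphenyl)-4H-chromen-4-one | COc1ccccc1-c1oc2c(OC)c(OC)cc(OC)c2c(=O)c1OC | target

Total step count: 8. Longest linear sequence: 8 steps (1 to 17); 9 and 10 are bought.

**Steps most likely to fail**

Step 6. Oxidative addition into the electron-rich, doubly ortho-substituted C–I bond may be slow. That would leave time for diethylamine to capture the aroylpalladium intermediate as an amide, or for coupling without CO uptake and closure to a benzofuran. The fallback sets out from 5 and 10 and comes back to the route at 13, making the C4–C4a bond by acylation instead of carbonylation. Alkyne 10 would be deprotonated with n-BuLi and acylated with N-methoxy-N-methylcarbamoyl chloride to give N-methoxy-N-methyl-3-(2-methoxyphenyl)prop-2-ynamide F1. Aryllithium 6, generated from 5 as in step 4, would be added to it at −78 °C (Weinreb ketone synthesis) to give 3-(2-methoxyphenyl)-1-[3,4,6-trimethoxy-2-(methoxymethoxy)phenyl]prop-2-yn-1-one F2. Catalytic HCl in MeOH would then free the phenol to give ynone 11, and Et2NH in EtOH would close it through 12 to 13.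

Step 4. Lithiation may take place partly at the position between the two methyl ethers, or the metalation may stay incomplete, so that the iodine ends up on the wrong carbon or 5 is recovered. The fallback sets out from 5 and comes back at 8, replacing the acetal by a much stronger carbamate directing group. Catalytic HCl in MeOH would give 2,3,5-trimethoxyphenol F3, and NaH with ClCONEt2 in THF would give 2,3,5-trimethoxyphenyl N,N-diethylcarbamate F4. Treatment with s-BuLi and TMEDA in THF at −78 °C, then I2 at the same temperature to forestall the anionic Fries shift, would give 2-iodo-3,5,6-trimethoxyphenyl N,N-diethylcarbamate F5. NaOH in EtOH at reflux would then cleave the carbamate to 8.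

Step 7. The amide base may add to the pyranone or open ring C instead of removing H3, or the hindered vinyllithium may be borylated incompletely, so that 13 returns after the oxidation. The fallback sets out from 13 and comes back at 16, oxidising the C2=C3 bond directly. Dimethyldioxirane in acetone/CH2Cl2 at 0 °C would give 2,3-epoxy-5,7,8-trimethoxy-2-(2-methoxyphenyl)chroman-4-one F6. Catalytic TsOH in CH2Cl2 would open the epoxide at C2, where the cation is stabilised by O1 and ring B, and loss of H3 would give flavonol 16.

**Further compounds**
F1 | step 6 | N-methoxy-N-methyl-3-(2-methoxyphenyl)prop-2-ynamide | CON(C)C(=O)C#Cc1ccccc1OC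
F2 | step 6 | 3-(2-methoxyphenyl)-1-[3,4,6-trimethoxy-2-(methoxymethoxy)phenyl]prop-2-yn-1-one | COCOc1c(C(=O)C#Cc2ccccc2OC)c(OC)cc(OC)c1OC
F3 | step 4 | 2,3,5-trimethoxyphenol | COc1cc(O)c(OC)c(OC)c1
F4 | step 4 | 2,3,5-trimethoxyphenyl N,N-diethylcarbamate | CCN(CC)C(=O)Oc1cc(OC)cc(OC)c1OC
F5 | step 4 | 2-iodo-3,5,6-trimethoxyphenyl N,N-diethylcarbamate | CCN(CC)C(=O)Oc1c(I)c(OC)cc(OC)c1OC
F6 | step 7 | 2,3-epoxy-5,7,8-trimethoxy-2-(2-methoxyphenyl)chroman-4-one | COc1ccccc1C12OC1C(=O)c1c(OC)cc(OC)c(OC)c1O2
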